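**Target check.** C24H28O5. It is a 2,2-dimethyl-2H-chromene with OMe at C7 and an (S)-CH(CH3)–O– group at C6. The enol ether is O–CH=C(Ar)(CH2OH) with the ether O and CH2OH on the same side, which makes it (Z). Ar is 2-hydroxy-4-methylphenyl.

**Assumption.** In the plant the pyran ring is taken to arise from a prenylated 4-hydroxyacetophenone by oxidation to a vinyl ortho-quinone methide and oxa-6π ring closure. Both benzene rings are bought.

**Handling note.** From the benzylic alcohol onward nothing sees acid: work-ups stay at pH 8 or above and silica is deactivated with Et3N.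

## Retrosynthetic overview
1. Enol ether plus CH2OH ⇒ 2-arylallyl ether, by allylic metalation, boron capture at the far CH2 and oxidation. The double bond moves next to O, and the chelated anion fixes (Z).
2. 2-Arylallyl ether ⇒ Suzuki coupling (boronic acid with free phenol) and Williamson reaction (2,3-dibromopropene) on (S)-encecalol. The benzylic C–O bond is never broken.
3. (S)-Encecalol ⇒ asymmetric hydrogenation of encecalin.
4. Encecalin ⇒ pyran ring closed directly on the complete, deactivated 4-hydroxy-2-methoxyacetophenone with a prenal unit (vinyl ortho-quinone methide, then oxa-6π). No later acylation and no propargyl ether are needed.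
5. Ring order: the pyran ring is the only ring made, and it is made first.

## Route

Step 1
Reactants: 1 1-(4-hydroxy-2-methoxyphenyl)ethan-1-one; 2 1,1-diethoxy-3-methylbut-2-ene (prenal diethyl acetal)
Product: 4 encecalin (1-(7-methoxy-2,2-dimethyl-2H-chromen-6-yl)ethan-1-one), via vinyl ortho-quinone methide 3 (not isolated)
Conditions: 2 (1.6 equiv), 3-picoline (0.5 equiv), p-xylene, 140 °C, EtOH distilled off, 24 h
Reagents that add atoms: none
Why: Thermal chromenylation of an acidic phenol with an enal acetal, in which acetal exchange, ortho C–C bond formation at C5 (para to OMe and less crowded than C3) and loss of the second ethanol give the same vinyl ortho-quinone methide that oxidation of the prenylphenol would give, and its oxa-6π electrocyclisation closes the pyran ring without creating a stereocentre.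

Step 2
Reactants: 4 encecalin
Product: 5 (S)-encecalol ((1S)-1-(7-methoxy-2,2-dimethyl-2H-chromen-6-yl)ethan-1-ol)
Conditions: H2 (8 atm), trans-RuCl2[(R)-xylbinap][(R)-daipen] (0.2 mol %), KOtBu (2 mol %), iPrOH, 25 °C
Reagents that add atoms: none
Why: Noyori bifunctional ketone hydrogenation (outer-sphere Ru–H/N–H transfer) reduces only C=O, leaves the chromene C=C alone, runs under base so the ionisable benzylic alcohol is safe, and the (R)/(R) ligand pair delivers hydride to the Re face of aryl methyl ketones to set the (S) centre.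

Step 3
Reactants: 5 (S)-encecalol; 6 2,3-dibromoprop-1-ene
Product: 8 6-[(1S)-1-(2-bromoprop-2-en-1-yloxy)ethyl]-7-methoxy-2,2-dimethyl-2H-chromene, via sodium alkoxide 7 (not isolated)
Conditions: NaH (1.2 equiv), THF/DMF 4:1, 0 °C; 6 (1.3 equiv), Bu4NI (5 mol %), 0 → 25 °C
Reagents that add atoms: none
Why: Williamson ether synthesis by SN2 at the allylic CH2Br (the vinylic bromide is inert), in which the C–O bond at the stereocentre is not broken and (S) is retained.

Step 4
Reactants: 8 bromoallyl ether; 9 (2-hydroxy-4-methylphenyl)boronic acid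
Product: 10 2-{3-[(1S)-1-(7-methoxy-2,2-dimethyl-2H-chromen-6-yl)ethoxy]prop-1-en-2-yl}-5-methylphenol
Conditions: 9 (1.4 equiv), Pd(dppf)Cl2 (3 mol %), K2CO3 (3 equiv), 1,4-dioxane/H2O 5:1, 70 °C
Reagents that add atoms: none
Why: Suzuki–Miyaura coupling of a 2-bromoallyl ether, which tolerates the free phenol as its phenoxide, needs no protecting group and leaves the remote stereocentre untouched under basic conditions.

Step 5
Reactants: 10 arylallyl ether phenol
Product: 13 target 2-{(1Z)-3-hydroxy-1-[(1S)-1-(7-methoxy-2,2-dimethyl-2H-chromen-6-yl)ethoxy]prop-1-en-2-yl}-5-methylphenol, via dipotassio allyl anion 11 (not isolated), via allylboronate 12 (not isolated)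
Conditions: n-BuLi/KOtBu/TMP(H) (2.3 equiv each), THF, −78 °C, 30 min; iPrOBpin (2.5 equiv), −78 → 0 °C; 2 M NaOH, 30 % H2O2, 0 °C; pH 8 phosphate work-up
Reagents that add atoms: hydrogen peroxide, OO
Why: The non-nucleophilic amide superbase (no addition to the styrene) removes the phenol proton and then the allylic OCH2 proton, the 1-alkoxyallyl anion adopts the chelated endo shape with the bulky ether group turned away from the aryl ring so that boron is taken up at the free CH2 end cis to the ether oxygen (Hoffmann-type (Z)-gamma-alkoxyallylboronate synthesis), and stereoretentive boronate oxidation gives the (Z)-enol ether alcohol without touching the (S) centre.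

## Compound list
1 | 1-(4-hydroxy-2-methoxyphenyl)ethan-1-one | CC(=O)c1ccc(O)cc1OC | starting material
2 | 1,1-diethoxy-3-methylbut-2-ene | CCOC(OCC)C=C(C)C | starting material
3 | (6Z)-4-acetyl-3-methoxy-6-(3-methylbut-2-en-1-ylidene)cyclohexa-2,4-dien-1-one | CC(=O)C1=C/C(=C/C=C(C)C)C(=O)C=C1OC | intermediate
4 | encecalin, 1-(7-methoxy-2,2-dimethyl-2H-chromen-6-yl)ethan-1-one | COc1cc2c(cc1C(C)=O)C=CC(C)(C)O2 | intermediate
5 | (S)-encecalol | COc1cc2c(cc1[C@H](C)O)C=CC(C)(C)O2 | intermediate
6 | 2,3-dibromoprop-1-ene | C=C(Br)CBr | starting material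
7 | sodium (1S)-1-(7-methoxy-2,2-dimethyl-2H-chromen-6-yl)ethan-1-olate | COc1cc2c(cc1[C@H](C)[O-])C=CC(C)(C)O2.[Na+] | intermediate
8 | 6-[(1S)-1-(2-bromoprop-2-en-1-yloxy)ethyl]-7-methoxy-2,2-dimethyl-2H-chromene | COc1cc2c(cc1[C@H](C)OCC(Br)=C)C=CC(C)(C)O2 | intermediate
9 | (2-hydroxy-4-methylphenyl)boronic acid | Cc1ccc(B(O)O)c(O)c1 | starting material
10 | 2-{3-[(1S)-1-(7-methoxy-2,2-dimethyl-2H-chromen-6-yl)ethoxy]prop-1-en-2-yl}-5-methylphenol | COc1cc2c(cc1[C@H](C)OCC(=C)c1ccc(C)cc1O)C=CC(C)(C)O2 | intermediate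
11 | dipotassium species: potassium phenoxide and endo 1-alkoxy-2-arylallylpotassium, drawn as the gamma-metalated form | COc1cc2c(cc1[C@H](C)O/C=C(\C[K])c1ccc(C)cc1[O-])C=CC(C)(C)O2.[K+] | intermediate
12 | potassium phenoxide of the gamma-alkoxyallyl pinacol boronate, ether O cis to CH2B | COc1cc2c(cc1[C@H](C)O/C=C(\CB1OC(C)(C)C(C)(C)O1)c1ccc(C)cc1[O-])C=CC(C)(C)O2.[K+] | intermediate
13 | target, (S,Z) | COc1cc2c(cc1[C@H](C)O/C=C(\CO)c1ccc(C)cc1O)C=CC(C)(C)O2 | target

## Count and risks
Total step count: 5. Longest linear sequence: 5 (1 → 4 → 5 → 8 → 10 → 13).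

**Step 5 (highest risk).**
- The base may metalate C8–H between the two ring oxygens instead of the allylic position.
- The easily migrating benzylic group may undergo a [1,2]- or [1,4]-Wittig shift.
- Boron may be taken up at the alpha carbon.
- The anion may leak some of the other double-bond isomer.

Fallback: make the vinyl C–O bond by cross-coupling on a vinyl iodide whose geometry is fixed beforehand. It sets out from 5 and comes back at 13. 2-bromo-5-methylphenol F1 is silylated (TIPSCl, imidazole, DMF) to (2-bromo-5-methylphenoxy)tri(propan-2-yl)silane F2. With Mg in THF this gives [4-methyl-2-(triisopropylsilyloxy)phenyl]magnesium bromide F3. Of this, 2.2 equiv add to prop-2-yn-1-ol F4 (CuI 10 mol %, THF, 25 to 50 °C) by alkoxide-directed anti-carbomagnesiation to give the five-membered oxamagnesacycle F5. I2 then gives (Z)-3-iodo-2-[4-methyl-2-(triisopropylsilyloxy)phenyl]prop-2-en-1-ol F6, with iodine cis to CH2OH. TBSCl and imidazole give its tert-butyldimethylsilyl ether F7. CuI (10 mol %), 3,4,7,8-tetramethyl-1,10-phenanthroline (20 mol %) and Cs2CO3 in toluene at 90 °C join F7 to 5, with retention at the double bond and at the carbinol carbon, to give the bis-silyl ether of the target F8. TBAF in THF at 0 °C frees both hydroxyl groups and gives 13. The fallback replaces steps 3 to 5.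

**Step 1.**
- The ring is deactivated by the para acetyl group.
- C3 competes with C5 as the site of attack.
- The reaction needs a long time at 140 °C.

Fallback: close the ring on the acyl-free, more nucleophilic phenol and bring the acetyl group in afterwards. It sets out from 2 and comes back at 4, and it is one step longer. 3-methoxyphenol F9 and 2 (3-picoline, p-xylene, 140 °C) give, through 3-methoxy-6-(3-methylbut-2-en-1-ylidene)cyclohexa-2,4-dien-1-one F10 and the same oxa-6π closure, 7-methoxy-2,2-dimethyl-2H-chromene F11. Friedel–Crafts acetylation (Ac2O, Sc(OTf)3 5 mol %, MeNO2, 0 °C) then goes to C6, which is para to the ring oxygen and ortho to OMe, and gives 4.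

**Step 4.**
- The electron-rich 2-hydroxyarylboronic acid may protodeboronate.
- The 2-palladated allyl ether may lose alkoxide to form an allene.

Fallback: reverse the polarity and avoid the vinyl bromide. It sets out from 7 and comes back at 10. Alkoxide 7 is alkylated with 3-bromoprop-1-yne F12 to give the (S)-propargyl ether F13. Markovnikov protoboration ((SIMes)CuCl 5 mol %, NaOtBu 5 mol %, B2pin2, MeOH, THF, −15 °C) gives the internal alkenyl pinacol boronate F14. This couples with 2-bromo-5-methylphenol F1 (Pd(dppf)Cl2, K2CO3, dioxane/H2O, 70 °C) to give 10.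

## Further compounds
F1 | step 5 | 2-bromo-5-methylphenol (bought) | Cc1ccc(Br)c(O)c1
F2 | step 5 | (2-bromo-5-methylphenoxy)tri(propan-2-yl)silane | Cc1ccc(Br)c(O[Si](C(C)C)(C(C)C)C(C)C)c1
F3 | step 5 | [4-methyl-2-(triisopropylsilyloxy)phenyl]magnesium bromide | Cc1ccc([Mg]Br)c(O[Si](C(C)C)(C(C)C)C(C)C)c1
F4 | step 5 | prop-2-yn-1-ol (bought) | C#CCO
F5 | step 5 | five-membered oxamagnesacycle, 4-aryl-2,5-dihydro-1,2-oxamagnesole | Cc1ccc(C2=C[Mg]OC2)c(O[Si](C(C)C)(C(C)C)C(C)C)c1
F6 | step 5 | (Z)-3-iodo-2-[4-methyl-2-(triisopropylsilyloxy)phenyl]prop-2-en-1-ol | I/C=C(\CO)c1ccc(C)cc1O[Si](C(C)C)(C(C)C)C(C)C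
F7 | step 5 | tert-butyldimethylsilyl ether of F6 | I/C=C(\CO[Si](C)(C)C(C)(C)C)c1ccc(C)cc1O[Si](C(C)C)(C(C)C)C(C)C
F8 | step 5 | bis-silyl ether of the target, (S,Z) | COc1cc2c(cc1[C@H](C)O/C=C(\CO[Si](C)(C)C(C)(C)C)c1ccc(C)cc1O[Si](C(C)C)(C(C)C)C(C)C)C=CC(C)(C)O2
F9 | step 1 | 3-methoxyphenol (bought) | COc1cccc(O)c1
F10 | step 1 | 3-methoxy-6-(3-methylbut-2-en-1-ylidene)cyclohexa-2,4-dien-1-one | O=C1C=C(OC)C=CC1=CC=C(C)C
F11 | step 1 | 7-methoxy-2,2-dimethyl-2H-chromene | COc1ccc2C=CC(C)(C)Oc2c1
F12 | step 4 | 3-bromoprop-1-yne (bought) | C#CCBr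
F13 | step 4 | 7-methoxy-2,2-dimethyl-6-[(1S)-1-(prop-2-yn-1-yloxy)ethyl]-2H-chromene | COc1cc2c(cc1[C@H](C)OCC#C)C=CC(C)(C)O2
F14 | step 4 | 2-{3-[(1S)-1-(7-methoxy-2,2-dimethyl-2H-chromen-6-yl)ethoxy]prop-1-en-2-yl}-4,4,5,5-tetramethyl-1,3,2-dioxaborolane | COc1cc2c(cc1[C@H](C)OCC(=C)B1OC(C)(C)C(C)(C)O1)C=CC(C)(C)O2
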